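The earlier runs and the new flask stem from a simulated flask with constants of no real substance, and the scatter is random.

Solid substrate cannot be what still moves target in the oak flask at 5.0 h, since the readings show 0.1% of it left at 1.00 h.

common to all: solid substrate 0.30 M

| run | temperature | remark | time |
|---|---|---|---|
| oak | 60 °C | the very flask that is asked about, followed so far |  |
| elm | 45 °C | run made earlier |  |
| flask | 60 °C |  | 5.0 h |

- oak (time / h: target / %, solid substrate / %): 0.333: 12.5, 36.0; 1.00: 21.1, 0.1; 2.00: 15.3, 0; 3.00: 13.5, 0.1; 4.00: 13.5, 0
- elm (time / h: target / %, solid substrate / %): 0.667: 27.8, 5.5; 2.00: 32.3, 0; 4.00: 24.6, 0.3; 6.00: 20.1, 0.3; 8.00: 17.8, 0.1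

(scatter of a reading: 0.5 percentage points)

- Thursday's: at 5.0 h raise the temperature by 15 K, then wait 10 h
- Wednesday's: change nothing and wait 10 h more
- Saturday's: at 5.0 h take out 90% of the target then present, then wait 10 h

- percentages count the solid substrate that a species holds: one target or isomer of the product counts as two
- solid, in amounts per volume of the solution: solid substrate
- removed target is counted in
- steps thought possible: solid substrate <-> starting material; 2 starting material <-> target; target <-> isomer of the product
- at the start none of the solid substrate is in solution

- target, in percent of the solid substrate first charged, at 5.0 h
- the option that brings most further target ("none" if no option brings more than 2 percentage points) (Thursday's / Wednesday's / Saturday's / none)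
- target present, with what was taken out counted in, in percent of the solid substrate first charged, after Thursday's
- target present, with what was taken out counted in, in percent of the solid substrate first charged, after Wednesday's

We build the oak flask one process at a time. Start with the main step, two starting material to target. Target climbs, and this step can also run back. Now add target to isomer of the product. Target drains, and the readings flatten at 13.5%, which is 7.6 percentage points below the highest reading, 21.1% at 1.00 h. The dissolving is the last piece, and it delays the climb.

The concentration we take to set the order of the fall is the excess of target over its flat level. We treat the fall as first order in that excess (pseudo-first-order). The elm run at 45 °C supports this, for its successive drops shrink by ratios of 0.584 and 0.511. In the oak flask the excess is 7.6 points at 1.00 h and 1.8 points at 2.00 h. That gives 0.481 h for the excess half-life, the time in which target's distance from its flat level halves.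

By 5.0 h the excess is 0.024 points, less than the scatter of 0.5 points. So we reckon 13.5% now, and the same after Wednesday's. The elm ratio puts the elm flat level at 15.4%, which is 1.9 points above the oak level and under the margin of 2 points. We let Thursday's repeat that step, which gives 11.6%. Saturday's banks 12.2% of the charge, and 10 h is 20.8 excess half-lives. Holding the flat share on what remains, we reckon a gain of 11 points, so we choose Saturday's.

The forecast has 13.5%, 13.5% after Wednesday's, 12.2% after Thursday's, and Saturday's, since “the plateau looks like true equilibrium”. The oak flask gives 12.4% at 5.0 h, 12.3% after Wednesday's, 12.7% after Thursday's, and Saturday's with 9.4 points further target.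

    solid substrate ⇌ starting material, rate k1*(cs1 - [starting material]) while solid is left; crystals form when [starting material] > cs1 (solubility = 0.260 M, k = 9.66 × 10⁻⁴ s⁻¹)
    2 starting material ⇌ target (K = 1.24 M⁻¹, k = 0.00430 M⁻¹ s⁻¹, Ea = 70.0 kJ mol⁻¹, ΔH = −32.0 kJ mol⁻¹)
    target ⇌ isomer of the product (K = 3.80, k = 4.91 × 10⁻⁴ s⁻¹, Ea = 104 kJ mol⁻¹, ΔH = −22.0 kJ mol⁻¹)
    (constants at 60 °C)

The neighbour flask read at 3.0 h is our second case. The excess half-life leaves 0.43 points of excess at that time, and that flask stands 0.79 points above the oak flask at 5.0 h. The oak flask itself has come to rest by 5.0 h, with target at 12.4%. The extra time makes no difference to target. Left to 50.0 h, far longer than our reckoned excess half-life of 0.481 h, the oak flask holds target at 12.3%, starting material at 40.7% and isomer of the product at 46.9%.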